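The route cuts the ethano bridge at its bond to C1 of ring B (the 3‑hydroxyphenyl ring). The bridge carbon at that bond is the terminal carbon of a styrene on ring A (the central methoxyphenol ring), and ring B carries its hydroxyl meta to the bridge, where no electrophilic substitution can place a chain. One operation therefore does the work: anti‑Markovnikov hydroboration of the unprotected vinyl bisphenol and B‑alkyl Suzuki–Miyaura coupling with 3‑bromophenol form the CH2–aryl bond at the final oxidation level and give the target directly. The styrene comes in four steps from a bromo‑dimethoxybenzaldehyde whose chelation‑controlled demethylation fixes the OH/OMe pattern of ring A.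

Key step: step 5

Remark: the target is achiral, so no stereocentre has to be set; the aldehyde starting material and the THP‑protected aryl Grignard solution are taken as catalogue items.

Step 1
Reactants: 1 2-bromo-4,6-dimethoxybenzaldehyde
Product: 2 2-bromo-6-hydroxy-4-methoxybenzaldehyde
Conditions: BCl3 (1 M in CH2Cl2, 1.5 equiv), CH2Cl2, −78 °C to 0 °C; aq. work-up
Reagents that add atoms: none
Why: Chelation-controlled Lewis-acid O-demethylation: BCl3 binds the aldehyde oxygen and the adjacent 6-OMe in a six-membered chelate, so chloride should cleave only that ortho methyl ether and leave the para 4-OMe, the C–Br bond and the aldehyde untouched.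

Step 2
Reactants: 2 2-bromo-6-hydroxy-4-methoxybenzaldehyde; 3 [4-(oxan-2-yloxy)phenyl]magnesium bromide
Product: 4 3-bromo-2-{hydroxy[4-(oxan-2-yloxy)phenyl]methyl}-5-methoxyphenol
Conditions: 3 (0.5 M in THF, 2.4 equiv), THF, 0 °C to rt; sat. aq. NH4Cl
Reagents that add atoms: none
Why: Grignard 1,2-addition: the first equivalent of 3 deprotonates the phenol and the second should add to the still electrophilic aldehyde of the magnesium phenoxide, the aryl bromide and the THP acetal being inert to an aryl Grignard; the carbinol and acetal stereocentres are left uncontrolled because step 3 erases both.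

Step 3
Reactants: 4 3-bromo-2-{hydroxy[4-(oxan-2-yloxy)phenyl]methyl}-5-methoxyphenol
Product: 5 3-bromo-2-[(4-hydroxyphenyl)methyl]-5-methoxyphenol
Conditions: Et3SiH (4 equiv), TFA (10 equiv), CH2Cl2, 0 °C to rt
Reagents that add atoms: none
Why: Ionic hydrogenation: TFA ionises the carbinol to a diarylmethyl cation stabilised by the ortho-OH/para-OMe ring and the para-oxygenated ring, Et3SiH delivers hydride to it, and the same acid cleaves the THP acetal (its oxocarbenium ion is reduced to oxane), so one operation should give the free bisphenol diarylmethane without touching C–Br.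

Step 4
Reactants: 5 3-bromo-2-[(4-hydroxyphenyl)methyl]-5-methoxyphenol
Product: 6 3-ethenyl-2-[(4-hydroxyphenyl)methyl]-5-methoxyphenol
Conditions: vinylboronic acid pinacol ester (2 equiv), Pd(OAc)2 (cat.), SPhos (cat.), K3PO4 (4 equiv), 1,4-dioxane/H2O, 80 °C
Reagents that add atoms: vinylboronic acid pinacol ester (4,4,5,5-tetramethyl-2-vinyl-1,3,2-dioxaborolane), C=CB1OC(C)(C)C(C)(C)O1
Why: Suzuki–Miyaura vinylation: oxidative addition into the only C–Br bond, transmetalation of the vinylboronate under aqueous phosphate and reductive elimination should install the vinyl group, the two phenols being tolerated as phenoxides with an electron-rich biarylphosphine ligand.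

Step 5
Reactants: 6 3-ethenyl-2-[(4-hydroxyphenyl)methyl]-5-methoxyphenol; 7 9-borabicyclo[3.3.1]nonane (9-BBN, handled as its dimer); 8 3-bromophenol
Product: 10 3-[2-(3-hydroxyphenyl)ethyl]-2-[(4-hydroxyphenyl)methyl]-5-methoxyphenol, via B-alkyl-9-BBN bis(aryloxyborane) 9 (not isolated)
Conditions: 7 (3.3 equiv B–H), THF, 0 °C to 60 °C; then 8 (1.2 equiv), PdCl2(dppf)·CH2Cl2 (cat.), 3 M aq. NaOH, THF/DMF, 65 °C; mildly acidic work-up
Reagents that add atoms: none
Why: Hydroboration/B-alkyl Suzuki–Miyaura coupling, the closest known reaction type being the cross-coupling of B-alkyl-9-BBN reagents with aryl bromides. 9-BBN should first cap both phenols of 6 as aryloxyboranes with loss of H2 and then add syn across the vinyl group with boron on the terminal carbon, giving 9. Hydroxide turns the B-alkyl unit into a four-coordinate borate and frees the phenoxides, Pd(0) inserts into the C–Br bond of 8, the primary alkyl group transmetalates with retention, and reductive elimination from the wide-bite-angle dppf complex should outrun β-hydride elimination to form the CH2–aryl bond. No ring is closed and no stereocentre is formed. The step needs anti-Markovnikov regioselectivity, which the bulk of 9-BBN and the ortho benzyl group flanking the vinyl group secure, and transfer of the primary alkyl group rather than a bicyclic B–C bond, which is inherent to 9-BBN. The meta relation of hydroxyl and chain on ring B is fixed by the bromide position in 8, so no regiochemical question arises on that ring.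

Compound list
1 | 2-bromo-4,6-dimethoxybenzaldehyde | COc1cc(OC)c(C=O)c(Br)c1 | starting material
2 | 2-bromo-6-hydroxy-4-methoxybenzaldehyde | COc1cc(O)c(C=O)c(Br)c1 | intermediate
3 | [4-(oxan-2-yloxy)phenyl]magnesium bromide (racemic THP acetal, solution in THF) | Br[Mg]c1ccc(OC2CCCCO2)cc1 | starting material
4 | 3-bromo-2-{hydroxy[4-(oxan-2-yloxy)phenyl]methyl}-5-methoxyphenol (mixture of diastereomers, both stereocentres uncontrolled) | COc1cc(O)c(C(O)c2ccc(OC3CCCCO3)cc2)c(Br)c1 | intermediate
5 | 3-bromo-2-[(4-hydroxyphenyl)methyl]-5-methoxyphenol | COc1cc(O)c(Cc2ccc(O)cc2)c(Br)c1 | intermediate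
6 | 3-ethenyl-2-[(4-hydroxyphenyl)methyl]-5-methoxyphenol | COc1cc(O)c(Cc2ccc(O)cc2)c(C=C)c1 | intermediate
7 | 9-borabicyclo[3.3.1]nonane (9-BBN) | B1C2CCCC1CCC2 | starting material
8 | 3-bromophenol | Oc1cccc(Br)c1 | starting material
9 | 9-{2-[3-(9-borabicyclo[3.3.1]nonan-9-yloxy)-2-{[4-(9-borabicyclo[3.3.1]nonan-9-yloxy)phenyl]methyl}-5-methoxyphenyl]ethyl}-9-borabicyclo[3.3.1]nonane (not isolated) | COc1cc(OB2C3CCCC2CCC3)c(Cc2ccc(OB3C4CCCC3CCC4)cc2)c(CCB2C3CCCC2CCC3)c1 | intermediate
10 | 3-[2-(3-hydroxyphenyl)ethyl]-2-[(4-hydroxyphenyl)methyl]-5-methoxyphenol | COc1cc(O)c(Cc2ccc(O)cc2)c(CCc2cccc(O)c2)c1 | target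

Total step count: 5
Longest linear sequence: 5 steps (1 → 2 → 4 → 5 → 6 → 10)

Steps most likely to fail

Step 5. The three acidic phenols consume borane and base, so hydroboration may stay incomplete or transmetalation may stall, and the alkylborane may protodeboronate before it couples. The fallback sets out from 6 and forms the same bond at the alkene oxidation level without boron. A Mizoroki–Heck coupling of 6 with 8 (Pd(OAc)2, P(o-tol)3, Et3N, DMF, 100 °C) should give the stilbene 3-[(E)-2-(3-hydroxyphenyl)ethenyl]-2-[(4-hydroxyphenyl)methyl]-5-methoxyphenol F1. Hydrogenation of its double bond (H2, Pd/C, EtOAc) comes back to the route at 10.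

Step 3. The stabilised diarylmethyl cation may be captured by the electron-rich phenol rings of a second molecule (Friedel–Crafts oligomerisation) faster than by the silane, and the THP-derived oxocarbenium ion may alkylate ring A. The fallback sets out from 4 and removes the benzylic oxygen under basic conditions through an ortho-quinone methide. Ethyl chloroformate/Et3N (THF, 0 °C) should acylate the phenol to 3-bromo-2-{hydroxy[4-(oxan-2-yloxy)phenyl]methyl}-5-methoxyphenyl ethyl carbonate F2. NaBH4 in aqueous THF should then trigger carbonate transfer to the benzylic alkoxide, 1,4-elimination and conjugate hydride addition, giving 3-bromo-5-methoxy-2-{[4-(oxan-2-yloxy)phenyl]methyl}phenol F3. PPTS in MeOH removes the THP group and comes back to the route at 5.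

Step 4. The newly formed styrene may be consumed in a Heck-type reaction with the arylpalladium species derived from 5, and the free hydroxystyrene may oligomerise during coupling and isolation. The fallback sets out from 5, carries the two carbons as an alkyne and never passes through a styrene.
- Sonogashira coupling with ethynyltrimethylsilane (PdCl2(PPh3)2, CuI, Et3N, DMF, 80 °C) should give 2-[(4-hydroxyphenyl)methyl]-5-methoxy-3-[(trimethylsilyl)ethynyl]phenol F4.
- K2CO3 in MeOH should give 3-ethynyl-2-[(4-hydroxyphenyl)methyl]-5-methoxyphenol F5.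
- A second Sonogashira coupling, with 8 under the same catalyst system, forms the bond to ring B at the alkyne level and should give 3-[(3-hydroxyphenyl)ethynyl]-2-[(4-hydroxyphenyl)methyl]-5-methoxyphenol F6.
- Hydrogenation (H2, Pd/C, EtOAc) reduces the alkyne to the ethano bridge and comes back to the route at 10.

Further compounds
F1 | step 5 | 3-[(E)-2-(3-hydroxyphenyl)ethenyl]-2-[(4-hydroxyphenyl)methyl]-5-methoxyphenol | COc1cc(O)c(Cc2ccc(O)cc2)c(/C=C/c2cccc(O)c2)c1
F2 | step 3 | 3-bromo-2-{hydroxy[4-(oxan-2-yloxy)phenyl]methyl}-5-methoxyphenyl ethyl carbonate | CCOC(=O)Oc1cc(OC)cc(Br)c1C(O)c1ccc(OC2CCCCO2)cc1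
F3 | step 3 | 3-bromo-5-methoxy-2-{[4-(oxan-2-yloxy)phenyl]methyl}phenol | COc1cc(O)c(Cc2ccc(OC3CCCCO3)cc2)c(Br)c1
F4 | step 4 | 2-[(4-hydroxyphenyl)methyl]-5-methoxy-3-[(trimethylsilyl)ethynyl]phenol | COc1cc(O)c(Cc2ccc(O)cc2)c(C#C[Si](C)(C)C)c1
F5 | step 4 | 3-ethynyl-2-[(4-hydroxyphenyl)methyl]-5-methoxyphenol | COc1cc(O)c(Cc2ccc(O)cc2)c(C#C)c1
F6 | step 4 | 3-[(3-hydroxyphenyl)ethynyl]-2-[(4-hydroxyphenyl)methyl]-5-methoxyphenol | COc1cc(O)c(Cc2ccc(O)cc2)c(C#Cc2cccc(O)c2)c1
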